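The synthesis rests on removing the quaternary carbon C1 from the seven-membered ring. What remains is C5–C10, with oxygen on C6 and C9 and methyl on C8, which is the ring of a methylhydroquinone ether. One intramolecular Buchner reaction of an α-methyl diazoketone puts C1 back between C5 and C10. It forms C1–C5 and C1–C10, closes the cyclopentane ring, widens the benzene ring to the cycloheptatriene and sets C1. The precursor is an enantiopure 2-diazo-5-aryl-6-methylheptan-3-one whose C4 oxygen and neighbouring phenol oxygen (O6) are bridged by iPr2Si. This lock fixes the face of attack and later releases the C4 alcohol and C6 ketone with fluoride instead of strong acid.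

Key step: step 7

Locants (hydroazulene): C1 angular-methyl carbon, C2, C3, C4 carbinol carbon bearing isopropyl, C5 angular CH, C6 aroyloxy carbon, C7=C8 (methyl on C8), C9 acetoxy carbon, C10. O4, O6 and O9 are the oxygens on those carbons. The target is (1R,4R,5S,6S,9S): the C1 methyl and O4 lie on one face, and H5, isopropyl, O6 and O9 on the other.

Assumption: the (S,S) form of silane 5 is taken to deliver allyl to the Si face of ketone 4. If the first run shows the other sense, the equally available (R,R) form is used and nothing else changes.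

Assumption: silane 5 and acid 20 are treated as catalogue compounds.

Design remarks:
- (a) The silylene bridge holds O4 in the arene plane, so C3 and isopropyl must stand on opposite faces. It also makes O4 a poor nucleophile toward the carbenoid.
- (b) The C2 oxygen is carried as a xanthate and removed by radical chemistry only after the triene and the enone are gone.
- (c) The two ring ketones are reduced one after the other, so each ester goes onto the only free secondary alcohol present.

Step 1
Reactants: 1 2,5-dimethoxytoluene; 2 isobutyryl chloride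
Product: 4 1-(2-hydroxy-5-methoxy-4-methylphenyl)-2-methylpropan-1-one, via dimethoxy ketone 3 (not isolated)
Conditions: AlCl3 (2.5 equiv), CH2Cl2, 0 °C then reflux; 1 M HCl
Reagents that add atoms: none
Why: Friedel–Crafts acylation enters para to the methyl group and ortho to a methoxy group, the only open activated site, and the excess AlCl3, chelated between the new carbonyl and the adjacent methoxy oxygen, then cleaves only that ether (chelation-directed aryl methyl ether cleavage), which frees the phenol needed in steps 2 and 3.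

Step 2
Reactants: 4 hydroxy ketone; 5 (3aS,7aS)-2-allyl-1,3-bis(4-bromobenzyl)-2-chlorooctahydro-1H-1,3,2-benzodiazasilole
Product: 6 (3R)-3-(2-hydroxy-5-methoxy-4-methylphenyl)-2-methylhex-5-en-3-ol
Conditions: 5 (1.5 equiv), toluene, 40 °C; then 1 M HCl, EtOAc
Reagents that add atoms: none
Why: Phenol-directed asymmetric allylation of a 2-hydroxyaryl ketone with a strained chiral allylchlorosilane, in which the phenol displaces chloride, the HCl formed protonates a ring nitrogen and raises the Lewis acidity of silicon, and allyl passes to the bound ketone in a closed chair-like array, a mode known to accept isopropyl and tert-butyl aryl ketones, so that the twofold-symmetric diamine chooses the Si face and sets C4 as R.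

Step 3
Reactants: 6 diol
Product: 7 (4R)-4-allyl-2,2,4-triisopropyl-6-methoxy-7-methyl-4H-1,3,2-benzodioxasiline
Conditions: iPr2Si(OTf)2 (1.1 equiv), 2,6-lutidine (3 equiv), CH2Cl2, 0 °C to rt
Reagents that add atoms: diisopropylsilyl bis(trifluoromethanesulfonate), CC(C)[Si](OS(=O)(=O)C(F)(F)F)(OS(=O)(=O)C(F)(F)F)C(C)C
Why: Silylene protection of a 1,3-related phenol and tertiary alcohol, in which the phenol is silylated first and the hindered carbinol then closes the six-membered ring intramolecularly on the remaining silyl triflate under buffered conditions that leave C4 untouched.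

Step 4
Reactants: 7 alkene
Product: 8 [(4R)-2,2,4-triisopropyl-6-methoxy-7-methyl-4H-1,3,2-benzodioxasilin-4-yl]acetaldehyde
Conditions: OsO4 (2 mol %), NaIO4 (4 equiv), 2,6-lutidine (2 equiv), dioxane/H2O 3:1, rt
Reagents that add atoms: osmium tetroxide (catalytic oxygen carrier), O=[Os](=O)(=O)=O; sodium periodate, [Na+].[O-]I(=O)(=O)=O
Why: Lemieux–Johnson cleavage (catalytic dihydroxylation followed by periodate glycol fission) touches only the terminal alkene and, unlike ozone, spares the electron-rich ring, while 2,6-lutidine keeps the medium neutral for the silylene and the β-silyloxy aldehyde.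

Step 5
Reactants: 8 aldehyde
Product: 9 [(4R)-2,2,4-triisopropyl-6-methoxy-7-methyl-4H-1,3,2-benzodioxasilin-4-yl]acetic acid
Conditions: NaClO2, NaH2PO4, 2-methylbut-2-ene, tBuOH/H2O, 0 °C to rt
Reagents that add atoms: sodium chlorite, [Na+].[O-]Cl=O
Why: Pinnick oxidation converts the aldehyde into the acid near pH 4 without enolisation, and 2-methylbut-2-ene takes up HOCl before it can chlorinate the arene.

Step 6
Reactants: 9 acid; 10 N-ethyl-N-nitrosourea
Product: 13 (4R)-4-(3-diazo-2-oxobutyl)-2,2,4-triisopropyl-6-methoxy-7-methyl-4H-1,3,2-benzodioxasiline, via diazoethane 11 (not isolated), via acid chloride 12 (not isolated)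
Conditions: (a) 9, 1-chloro-N,N,2-trimethylprop-1-en-1-amine, CH2Cl2, 0 °C; (b) added to CH3CHN2 (3 equiv, from 10, 50% aq KOH, Et2O, −10 °C, dried over KOH), Et2O, −20 to 0 °C
Reagents that add atoms: none
Why: Acylation of a diazoalkane (first stage of the Arndt–Eistert sequence), in which the neutral chloroenamine makes the acid chloride without free HCl, diazoethane is acylated at carbon and a second equivalent removes HCl, which is the standard entry to 2-diazo-5-arylpentan-3-ones and needs no enolate next to the β-silyloxy carbon.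

Step 7
Reactants: 13 diazoketone
Product: 15 (1R,4R)-3-isopropyl-7-methoxy-6,8a-dimethyl-3,4-(diisopropylsilanediyldioxy)-2,3-dihydroazulen-1(8aH)-one, via norcaradiene 14 (not isolated)
Conditions: Rh2(OAc)4 (1 mol %), CH2Cl2 (0.005 M), reflux, 13 added over 3 h, acid-free glassware
Reagents that add atoms: none
Why: Rh2(OAc)4 removes N2 from 13 and the electrophilic keto carbenoid at C1 adds suprafacially to the C5–C10 π bond of the electron-rich ring to give norcaradiene 14, which is the intramolecular Buchner reaction of 1-diazo-4-arylbutan-2-ones in its known α-methyl variant. The five-membered ring closes in this [2+1] addition through C1–C5 (tether C1–C2–C3–C4–C5, carbonyl exo on the cyclopropane), and the seven-membered ring arises when 14 opens by disrotatory 6π electrocyclic cleavage of C5–C10, which relieves a cyclopropane shared by three rings. The only new stereocentre, C1, is controlled by C4: the siladioxine ring keeps O4 in the arene plane beside O6, C3 and isopropyl therefore stand on opposite faces, the carbenoid can reach only the face that carries C3, and the tether geometry then places the methyl group endo, that is cis to O4 and trans to isopropyl. Site selectivity for C5–C10 over C5–C6 follows from the oxygen on C6, which makes that bond fully substituted, whereas C10 carries hydrogen. Chemoselectivity over 1,2-hydride migration from the methyl group, insertion into the isopropyl C–H and attack on O4 rests on the high π-nucleophilicity of the dioxygenated ring, on the proximity enforced by the lock and on the low basicity and shielding of a silylated oxygen. Slow addition at high dilution suppresses azine and carbene-dimer formation, and the absence of acid prevents rearrangement to the 2-tetralone.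

Step 8
Reactants: 15 trienone
Product: 16 (1R,2S,4R)-2-alcohol of 15 (C2 hydroxyl on the isopropyl face, trans to O4 and to the C1 methyl)
Conditions: iBu2AlH (1.5 equiv), CH2Cl2, −78 °C; aq KNaC4H4O6 (tartrate)
Reagents that add atoms: none
Why: 1,2-Reduction of the neopentyl cyclopentanone by iBu2AlH, which is inert to both enol ethers, should come from the face opposite the pseudoaxial isopropyl group and give the 2S alcohol, a temporary centre erased in step 15, and the ketone is removed at this point because it is what drives acid-induced rearrangement of the triene to a tetralone.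

Step 9
Reactants: 16 alcohol
Product: 17 (1R,2S,4R)-O-(C2) S-methyl dithiocarbonate (xanthate) of 16
Conditions: NaH, CS2, THF, 0 °C; then MeI, rt
Reagents that add atoms: carbon disulfide, S=C=S; iodomethane, CI
Why: Xanthate formation (first stage of the Barton–McCombie deoxygenation) works on hindered alkoxides because CS2 is small, the substrate has no base-labile group or acidic C–H, the alkoxide lies trans to O4 and cannot reach silicon, and the radical stage is postponed because a C2 radical beside the vinyl groups on C1 of the triene would invite 1,2-vinyl migration.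

Step 10
Reactants: 17 xanthate
Product: 18 (1R,2S,4R,5R)-4-hydroxy-4-isopropyl-1,8-dimethyl-2-[(methylsulfanyl)carbonothioyloxy]hydroazul-7-ene-6,9-dione (trans-fused)
Conditions: 48% aq HF, MeCN, 0 °C to rt; cold aq NaHCO3
Reagents that add atoms: water, O
Why: Enol ether hydrolysis and fluoride desilylation in one flask, in which protonation at the unsubstituted C10 hydrolyses the methyl enol ether first and ends the norcaradiene equilibrium, fluoride then breaks the O6 enol Si–O bond before the O4–Si bond so that a free tertiary allylic alcohol never sits beside an enol ether and ionisation at C4 is avoided, and the C5 proton is placed reversibly through the enol so that the trans-fused 5R ketone should prevail, with C6 anti to isopropyl and O4–H hydrogen-bonded to the C6 carbonyl.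

Step 11
Reactants: 18 hydroxy enedione
Product: 19 (1R,2S,4R,5S,6S)-4,6-dihydroxy-4-isopropyl-1,8-dimethyl-2-[(methylsulfanyl)carbonothioyloxy]hydroazul-7-en-9-one
Conditions: Me4NBH(OAc)3 (6 equiv), MeCN/AcOH 1:1, −20 to 0 °C
Reagents that add atoms: none
Why: Evans–Saksena reduction, in which the reagent exchanges an acetate for O4 and delivers hydride within the molecule to the C6 face syn to O4 to give the 4,6-anti diol (6S), leaves the undirected C9 enone alone, and can act only on the trans-fused epimer, so that any cis-fused ketone should drain through its enol in the acetic acid/acetate buffer.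

Step 12
Reactants: 19 diol enone; 20 4-(tert-butyldimethylsilyloxy)benzoic acid
Product: 21 (1R,2S,4R,5S,6S)-6-[4-(tert-butyldimethylsilyloxy)benzoyloxy] derivative of 19
Conditions: 20 (1.5 equiv), dicyclohexylcarbodiimide, 4-(dimethylamino)pyridine, CH2Cl2, rt
Reagents that add atoms: none
Why: Steglich esterification acylates the only secondary alcohol, the tertiary O4–H being inert, as is known for the C6 hydroxyl of 4,6-dihydroxydaucanes, and no stereocentre is touched.

Step 13
Reactants: 21 ester enone
Product: 22 (1R,2S,4R,5S,6S,9R)-9-alcohol of 21 (O9 pseudoaxial, on the face of the C1 methyl)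
Conditions: (S)-1-methyl-3,3-diphenyltetrahydro-1H,3H-pyrrolo[1,2-c][1,3,2]oxazaborole (0.3 equiv), catecholborane (3 equiv), toluene, −78 to −40 °C; MeOH, aq NaHCO3
Reagents that add atoms: none
Why: Corey–Bakshi–Shibata 1,2-reduction of an α-methyl cycloalkenone, in which the S catalyst (alkenyl side as the large group) sends hydride to the face away from the axial C1 methyl, the face the substrate itself prefers, so that reagent and substrate should reinforce each other to give the 9R alcohol while esters, xanthate and silyl ether are left alone.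

Step 14
Reactants: 22 allylic alcohol
Product: 23 (1R,2S,4R,5S,6S,9S)-9-acetate (inverted at C9)
Conditions: PPh3, diisopropyl azodicarboxylate, AcOH, toluene, 0 °C to rt
Reagents that add atoms: acetic acid, CC(=O)O
Why: Mitsunobu reaction, in which acetate displaces the activated pseudoaxial oxygen with inversion from the open face opposite the C1 methyl and so installs the equatorial 9S acetate in the acylation step itself, the tertiary alcohol and the silylated phenol being unreactive and attack at C7 being disfavoured by the acyloxy-bearing C6.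

Step 15
Reactants: 23 xanthate diester
Product: 24 (1R,4R,5S,6S,9S)-9-acetoxy-6-[4-(tert-butyldimethylsilyloxy)benzoyloxy]-4-hydroxy-4-isopropyl-1,8-dimethylhydroazul-7-ene
Conditions: Bu3SnH (2 equiv), azobisisobutyronitrile (0.2 equiv), toluene, 90 °C
Reagents that add atoms: none
Why: Barton–McCombie deoxygenation, in which the secondary C2 radical now has only saturated carbons on C1, cannot reach the C7=C8 bond across the trans-fused frame and is quenched by the stannane, while allylic esters, the free tertiary alcohol and the aryl silyl ether tolerate stannyl radicals.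

Step 16
Reactants: 24 silyl ether
Product: 25 target CNP0305796.2
Conditions: Bu4NF/AcOH 1:1 (1.2 equiv), THF, 0 °C
Reagents that add atoms: none
Why: Fluoride cleavage of a phenolic silyl ether is fast at 0 °C, and the acetic acid buffer keeps the phenoxide from attacking or shifting either ester, so that all five stereocentres stay as set.

Compound list
1 | 2,5-dimethoxytoluene | Cc1cc(OC)ccc1OC | starting material
2 | isobutyryl chloride | CC(C)C(=O)Cl | starting material
3 | 1-(2,5-dimethoxy-4-methylphenyl)-2-methylpropan-1-one | CC(C)C(=O)c1cc(OC)c(C)cc1OC | intermediate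
4 | 1-(2-hydroxy-5-methoxy-4-methylphenyl)-2-methylpropan-1-one | CC(C)C(=O)c1cc(OC)c(C)cc1O | intermediate
5 | (3aS,7aS)-2-allyl-1,3-bis(4-bromobenzyl)-2-chlorooctahydro-1H-1,3,2-benzodiazasilole | C=CC[Si]1(Cl)N(Cc2ccc(Br)cc2)[C@H]2CCCC[C@@H]2N1Cc1ccc(Br)cc1 | starting material
6 | (3R)-3-(2-hydroxy-5-methoxy-4-methylphenyl)-2-methylhex-5-en-3-ol | C=CC[C@@](O)(C(C)C)c1cc(OC)c(C)cc1O | intermediate
7 | (4R)-4-allyl-2,2,4-triisopropyl-6-methoxy-7-methyl-4H-1,3,2-benzodioxasiline | C=CC[C@]1(C(C)C)O[Si](C(C)C)(C(C)C)Oc2cc(C)c(OC)cc21 | intermediate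
8 | [(4R)-2,2,4-triisopropyl-6-methoxy-7-methyl-4H-1,3,2-benzodioxasilin-4-yl]acetaldehyde | O=CC[C@]1(C(C)C)O[Si](C(C)C)(C(C)C)Oc2cc(C)c(OC)cc21 | intermediate
9 | [(4R)-2,2,4-triisopropyl-6-methoxy-7-methyl-4H-1,3,2-benzodioxasilin-4-yl]acetic acid | OC(=O)C[C@]1(C(C)C)O[Si](C(C)C)(C(C)C)Oc2cc(C)c(OC)cc21 | intermediate
10 | N-ethyl-N-nitrosourea | CCN(N=O)C(N)=O | starting material
11 | diazoethane | CC=[N+]=[N-] | intermediate
12 | [(4R)-2,2,4-triisopropyl-6-methoxy-7-methyl-4H-1,3,2-benzodioxasilin-4-yl]acetyl chloride | ClC(=O)C[C@]1(C(C)C)O[Si](C(C)C)(C(C)C)Oc2cc(C)c(OC)cc21 | intermediate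
13 | (4R)-4-(3-diazo-2-oxobutyl)-2,2,4-triisopropyl-6-methoxy-7-methyl-4H-1,3,2-benzodioxasiline, the O,O-diisopropylsilylene derivative of (5R)-2-diazo-5-hydroxy-5-(2-hydroxy-5-methoxy-4-methylphenyl)-6-methylheptan-3-one | CC(=[N+]=[N-])C(=O)C[C@]1(C(C)C)O[Si](C(C)C)(C(C)C)Oc2cc(C)c(OC)cc21 | intermediate
14 | norcaradiene: cyclopropane C1–C5–C10 on the ring face that carried C3, C1 methyl endo over the 6-silyloxy-9-methoxy-8-methylcyclohexadiene, C2 carbonyl exo, O4–Si(iPr)2–O6 bridge retained | COC1=C(C)C=C2O[Si](C(C)C)(C(C)C)O[C@@]3(C(C)C)CC(=O)[C@]4(C)[C@@H]1[C@@]243 | intermediate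
15 | (1R,4R)-hydroazula-5,7,9-trien-2-one with 1-Me, 8-Me, 4-iPr, 9-OMe and an O4–Si(iPr)2–O6 bridge; 3-isopropyl-7-methoxy-6,8a-dimethyl-3,4-(diisopropylsilanediyldioxy)-2,3-dihydroazulen-1(8aH)-one | COC1=C[C@@]2(C)C(=O)C[C@]3(C(C)C)O[Si](C(C)C)(C(C)C)OC(C=C1C)=C23 | intermediate
16 | (1R,2S,4R)-2-alcohol of 15 | COC1=C[C@@]2(C)[C@@H](O)C[C@]3(C(C)C)O[Si](C(C)C)(C(C)C)OC(C=C1C)=C23 | intermediate
17 | (1R,2S,4R)-2-O-[(methylsulfanyl)carbonothioyl] derivative of 16 | COC1=C[C@@]2(C)[C@@H](OC(=S)SC)C[C@]3(C(C)C)O[Si](C(C)C)(C(C)C)OC(C=C1C)=C23 | intermediate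
18 | (1R,2S,4R,5R)-4-hydroxy-4-isopropyl-1,8-dimethyl-2-[(methylsulfanyl)carbonothioyloxy]hydroazul-7-ene-6,9-dione, trans-fused | O=C1C[C@@]2(C)[C@@H](OC(=S)SC)C[C@@](O)(C(C)C)[C@@H]2C(=O)C=C1C | intermediate
19 | (1R,2S,4R,5S,6S)-4,6-dihydroxy-4-isopropyl-1,8-dimethyl-2-[(methylsulfanyl)carbonothioyloxy]hydroazul-7-en-9-one | O=C1C[C@@]2(C)[C@@H](OC(=S)SC)C[C@@](O)(C(C)C)[C@@H]2[C@@H](O)C=C1C | intermediate
20 | 4-(tert-butyldimethylsilyloxy)benzoic acid | CC(C)(C)[Si](C)(C)Oc1ccc(cc1)C(=O)O | starting material
21 | (1R,2S,4R,5S,6S)-6-[4-(tert-butyldimethylsilyloxy)benzoyloxy]-4-hydroxy-9-oxo xanthate | O=C1C[C@@]2(C)[C@@H](OC(=S)SC)C[C@@](O)(C(C)C)[C@@H]2[C@@H](OC(=O)c2ccc(O[Si](C)(C)C(C)(C)C)cc2)C=C1C | intermediate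
22 | (1R,2S,4R,5S,6S,9R)-9-alcohol of 21 | O[C@@H]1C[C@@]2(C)[C@@H](OC(=S)SC)C[C@@](O)(C(C)C)[C@@H]2[C@@H](OC(=O)c2ccc(O[Si](C)(C)C(C)(C)C)cc2)C=C1C | intermediate
23 | (1R,2S,4R,5S,6S,9S)-9-acetate xanthate | CC(=O)O[C@H]1C[C@@]2(C)[C@@H](OC(=S)SC)C[C@@](O)(C(C)C)[C@@H]2[C@@H](OC(=O)c2ccc(O[Si](C)(C)C(C)(C)C)cc2)C=C1C | intermediate
24 | (1R,4R,5S,6S,9S)-O-tert-butyldimethylsilyl ether of the target | CC(=O)O[C@H]1C[C@@]2(C)CC[C@@](O)(C(C)C)[C@@H]2[C@@H](OC(=O)c2ccc(O[Si](C)(C)C(C)(C)C)cc2)C=C1C | intermediate
25 | CNP0305796.2, (1R,4R,5S,6S,9S)-9-acetoxy-4-hydroxy-6-(4-hydroxybenzoyloxy)-4-isopropyl-1,8-dimethylhydroazul-7-ene | CC(=O)O[C@H]1C[C@@]2(C)CC[C@@](O)(C(C)C)[C@@H]2[C@@H](OC(=O)c2ccc(O)cc2)C=C1C | target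

Total step count: 16. Longest linear sequence: 16 steps (1 to 25).

Steps most likely to fail

Step 7. The carbenoid may be lost to 1,2-hydride migration from the α-methyl group, to insertion into the isopropyl methine C–H or to attack on O4. This becomes more likely if the strain of the emerging peri-fused siladioxine slows addition to the arene. The fallback gives up the silicon lock and hands facial control to allylic strain plus a chiral catalyst.
- It sets out from diol 6, and Et3SiOTf with 2,6-lutidine gives the bis(triethylsilyl) ether F1.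
- Lemieux–Johnson cleavage gives the aldehyde F2, and Pinnick oxidation gives the acid F3.
- The chloroenamine of step 6 gives the acid chloride F4, and diazoethane 11 gives the open-chain diazoketone F5.
- Cu(MeCN)4PF6 with the matched enantiomer of 2,2'-(propane-2,2-diyl)bis(4-tert-butyl-4,5-dihydrooxazole) carries out the Buchner reaction on a freely rotating tether. In that tether the small oxygen, not isopropyl, should lie in the arene plane beside O6, and the product is the bis-silylated azulenone F6.
- iBu2AlH gives the alcohol F7, and NaH, CS2 and MeI give the xanthate F8.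
- Aqueous HF in MeCN brings the material back to the route at 18.

Step 10. Once the strongly activating ene-dione is in place, the tertiary aldol may be lost by β-elimination or by retro-aldol cleavage of C4–C5. Protonation at C5 may also come from the face of the C1 methyl without later equilibration. The fallback keeps C9 masked, so that the aldol only ever belongs to a simple enone.
- It sets out from 17, and ethane-1,2-diol with pyridinium 4-toluenesulfonate in CH2Cl2 exchanges the methyl enol ether for the C9 dioxolane F9.
- Et3N·3HF in THF, non-aqueous and near neutral, removes the silylene and gives the hydroxy enone ketal F10.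
- Me4NBH(OAc)3 under the conditions of step 11 gives the diol ketal F11.
- Aqueous oxalic acid in THF removes the allylic ketal, and the material returns to the route at 19.

Step 14. The activated pseudoaxial C9 oxygen may leave by elimination toward C10, or acetate may enter at C7 with allylic shift, in place of clean inversion. The fallback avoids inversion altogether.
- It sets out from enone 21, which is reduced under pure reagent control with a full equivalent of (R)-1-methyl-3,3-diphenyltetrahydro-1H,3H-pyrrolo[1,2-c][1,3,2]oxazaborole and catecholborane. Hydride is delivered to the methyl-bearing face and gives the 9S alcohol F12, which is separated from any 22.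
- Ac2O, pyridine and 4-(dimethylamino)pyridine return the material to the route at 23.

Further compounds
F1 | step 7 | (3R)-3-[5-methoxy-4-methyl-2-(triethylsilyloxy)phenyl]-2-methyl-3-(triethylsilyloxy)hex-5-ene | C=CC[C@@](O[Si](CC)(CC)CC)(C(C)C)c1cc(OC)c(C)cc1O[Si](CC)(CC)CC
F2 | step 7 | (3R)-3-[5-methoxy-4-methyl-2-(triethylsilyloxy)phenyl]-4-methyl-3-(triethylsilyloxy)pentanal | O=CC[C@@](O[Si](CC)(CC)CC)(C(C)C)c1cc(OC)c(C)cc1O[Si](CC)(CC)CC
F3 | step 7 | (3R)-3-[5-methoxy-4-methyl-2-(triethylsilyloxy)phenyl]-4-methyl-3-(triethylsilyloxy)pentanoic acid | OC(=O)C[C@@](O[Si](CC)(CC)CC)(C(C)C)c1cc(OC)c(C)cc1O[Si](CC)(CC)CC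
F4 | step 7 | acid chloride of F3 | ClC(=O)C[C@@](O[Si](CC)(CC)CC)(C(C)C)c1cc(OC)c(C)cc1O[Si](CC)(CC)CC
F5 | step 7 | (5R)-2-diazo-5-[5-methoxy-4-methyl-2-(triethylsilyloxy)phenyl]-6-methyl-5-(triethylsilyloxy)heptan-3-one | CC(=[N+]=[N-])C(=O)C[C@@](O[Si](CC)(CC)CC)(C(C)C)c1cc(OC)c(C)cc1O[Si](CC)(CC)CC
F6 | step 7 | (1R,4R)-3-isopropyl-7-methoxy-6,8a-dimethyl-3,4-bis(triethylsilyloxy)-2,3-dihydroazulen-1(8aH)-one | COC1=C[C@@]2(C)C(=O)C[C@@](O[Si](CC)(CC)CC)(C(C)C)C2=C(O[Si](CC)(CC)CC)C=C1C
F7 | step 7 | (1R,2S,4R)-2-alcohol of F6 | COC1=C[C@@]2(C)[C@@H](O)C[C@@](O[Si](CC)(CC)CC)(C(C)C)C2=C(O[Si](CC)(CC)CC)C=C1C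
F8 | step 7 | (1R,2S,4R)-2-O-[(methylsulfanyl)carbonothioyl] derivative of F7 | COC1=C[C@@]2(C)[C@@H](OC(=S)SC)C[C@@](O[Si](CC)(CC)CC)(C(C)C)C2=C(O[Si](CC)(CC)CC)C=C1C
F9 | step 10 | (1R,2S,4R)-C9 ethylene ketal of the 5,7-diene with O4–Si(iPr)2–O6 bridge and C2 xanthate | CC1=CC2=C3[C@@](C)(CC14OCCO4)[C@@H](OC(=S)SC)C[C@]3(C(C)C)O[Si](C(C)C)(C(C)C)O2
F10 | step 10 | (1R,2S,4R,5R)-4-hydroxy-6-oxo-hydroazul-7-ene C9 ethylene ketal, C2 xanthate, trans-fused | C13(OCCO3)C[C@@]2(C)[C@@H](OC(=S)SC)C[C@@](O)(C(C)C)[C@@H]2C(=O)C=C1C
F11 | step 10 | (1R,2S,4R,5S,6S)-4,6-dihydroxy-hydroazul-7-ene C9 ethylene ketal, C2 xanthate | C13(OCCO3)C[C@@]2(C)[C@@H](OC(=S)SC)C[C@@](O)(C(C)C)[C@@H]2[C@@H](O)C=C1C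
F12 | step 14 | (1R,2S,4R,5S,6S,9S)-9-alcohol, C9 epimer of 22 | O[C@H]1C[C@@]2(C)[C@@H](OC(=S)SC)C[C@@](O)(C(C)C)[C@@H]2[C@@H](OC(=O)c2ccc(O[Si](C)(C)C(C)(C)C)cc2)C=C1C
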